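**Retrosynthetic overview**

- Target ⇐ O‑formylation and desilylation ⇐ γ‑hydroxy enal ⇐ (methoxymethylenation, vinylogous epoxide opening) epoxy ketone ⇐ (epoxidation anti to CH3‑20) trans‑fused bicyclic enone with C6=C7–C8=O.
- Key disconnection: C5–C10 and C6–C7 of that enone are made in one operation, an amine‑catalysed intramolecular Michael addition/aldol condensation of an acyclic C6 aldehyde/C8 methyl ketone. Ring A closes first (Michael), ring B second (aldol).
- Enabling feature: in ring B the carbinol carbon C6 and C8 (which carries the formyl carbon C17) are 1,3 to each other and 1,5 across the C5–C10 bond. With C6 as aldehyde and C7–C8 as acetyl, C5 and C7 are donors and C10 and C6 acceptors.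
- Acyclic precursor ⇐ B‑alkyl Suzuki coupling (C1–C10) of an acetylacetone‑derived enol triflate with an alkene from 2,2‑dimethylpent‑4‑enal, then Negishi coupling (C12–C13) with a (Z)‑enol triflate that fixes the 13E geometry.

Key step: step 12

Remark: atom numbers in the text are labdane numbers (C15 ester, C16 formyloxymethyl, C17 formyl, C20 angular methyl). Compounds 2 and 11–17 are used as mixtures of double‑bond isomers at the enol ether and, from 12 on, at the tetrasubstituted C9=C10 bond.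

**Route**

Step 1
Reactants: 1 2,2‑dimethylpent‑4‑enal
Product: 2 1‑methoxy‑3,3‑dimethylhexa‑1,5‑diene (E/Z mixture)
Conditions: MeOCH2PPh3Cl, KOtBu, THF, 0 °C → rt
Reagents that add atoms: (methoxymethyl)triphenylphosphonium chloride, [Cl-].COC[P+](c1ccccc1)(c1ccccc1)c1ccccc1
Why: Wittig olefination of the non‑enolisable α‑quaternary aldehyde gives the enol ether as a masked, one‑carbon‑homologated aldehyde (the future C6); the E/Z ratio does not matter.

Step 2
Reactants: 3 methyl glycolate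
Product: 4 methyl 2‑[(tert‑butyldiphenylsilyl)oxy]acetate
Conditions: tert‑butyl(chloro)diphenylsilane, imidazole, CH2Cl2, 0 °C → rt
Reagents that add atoms: tert‑butyl(chloro)diphenylsilane, CC(C)(C)[Si](Cl)(c1ccccc1)c1ccccc1
Why: Standard silyl ether formation on the primary alcohol, with a silyl group that later survives aqueous acid and base.

Step 3
Reactants: 4 methyl 2‑[(tert‑butyldiphenylsilyl)oxy]acetate
Product: 5 methyl 4‑[(tert‑butyldiphenylsilyl)oxy]‑3‑oxobutanoate
Conditions: MeOAc, LiN(iPr)2 (2.2 equiv), THF, −78 → −40 °C; aq. NH4Cl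
Reagents that add atoms: methyl acetate, COC(C)=O
Why: Crossed Claisen condensation in which the lithium enolate of methyl acetate acylates at the activated α‑silyloxy ester and the product is held as its enolate by the second equivalent.

Step 4
Reactants: 5 methyl 4‑[(tert‑butyldiphenylsilyl)oxy]‑3‑oxobutanoate
Product: 6 methyl (2Z)‑4‑[(tert‑butyldiphenylsilyl)oxy]‑3‑{[(trifluoromethyl)sulfonyl]oxy}but‑2‑enoate
Conditions: Tf2O, aq. LiOH, toluene, 5 °C
Reagents that add atoms: trifluoromethanesulfonic anhydride, O=S(=O)(OS(=O)(=O)C(F)(F)F)C(F)(F)F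
Why: O‑sulfonylation of the chelated lithium (Z)‑enolate of the β‑keto ester should give the (Z)‑enol triflate (triflate cis to the ester), the geometry that becomes the 13E double bond after stereoretentive coupling.

Step 5
Reactants: 7 pentane‑2,4‑dione; 8 tert‑butyl(2‑iodoethoxy)dimethylsilane
Product: 9 3‑{2‑[(tert‑butyldimethylsilyl)oxy]ethyl}pentane‑2,4‑dione
Conditions: K2CO3, acetone, 56 °C
Reagents that add atoms: none
Why: C‑alkylation (SN2) of the soft diketone enolate with a primary iodide installs C11–C12 with an oxygen handle for the later C12–C13 coupling.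

Step 6
Reactants: 9 3‑{2‑[(tert‑butyldimethylsilyl)oxy]ethyl}pentane‑2,4‑dione
Product: 10 3‑{2‑[(tert‑butyldimethylsilyl)oxy]ethyl}‑4‑oxopent‑2‑en‑2‑yl trifluoromethanesulfonate
Conditions: Tf2O, Et3N, CH2Cl2, −78 → 0 °C
Reagents that add atoms: trifluoromethanesulfonic anhydride, O=S(=O)(OS(=O)(=O)C(F)(F)F)C(F)(F)F
Why: O‑triflation of the diketone enolate gives the vinylogous acyl triflate, and because the diketone is symmetric only one constitution can form.

Step 7
Reactants: 2 1‑methoxy‑3,3‑dimethylhexa‑1,5‑diene; 10 enol triflate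
Product: 12 3‑{2‑[(tert‑butyldimethylsilyl)oxy]ethyl}‑10‑methoxy‑4,8,8‑trimethyldeca‑3,9‑dien‑2‑one, via alkylborane 11 (not isolated)
Conditions: 9‑BBN‑H, THF, 0 °C → rt; then 10, PdCl2(dppf) (5 mol %), aq. K3PO4, DMF, rt → 50 °C
Reagents that add atoms: none
Why: B‑alkyl Suzuki–Miyaura coupling, in which 9‑BBN‑H hydroborates only the monosubstituted terminal alkene (anti‑Markovnikov) and the alkylborane couples with the electron‑poor vinyl triflate to form C1–C10 and the tetrasubstituted enone.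

Step 8
Reactants: 12 silyl ether
Product: 13 3‑(2‑hydroxyethyl)‑10‑methoxy‑4,8,8‑trimethyldeca‑3,9‑dien‑2‑one
Conditions: Bu4NF, THF, 0 °C
Reagents that add atoms: none
Why: Fluoride‑induced desilylation of the primary silyl ether, to which enol ether and enone are inert.

Step 9
Reactants: 13 primary alcohol
Product: 14 3‑(2‑iodoethyl)‑10‑methoxy‑4,8,8‑trimethyldeca‑3,9‑dien‑2‑one
Conditions: I2, PPh3, imidazole, CH2Cl2, 0 °C
Reagents that add atoms: iodine, [I][I]
Why: Appel‑type iodination (SN2 on the alkoxyphosphonium salt) under imidazole buffering, which protects the enol ether.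

Step 10
Reactants: 14 primary iodide; 6 (Z)‑enol triflate
Product: 16 methyl (2E)‑6‑acetyl‑3‑{[(tert‑butyldiphenylsilyl)oxy]methyl}‑13‑methoxy‑7,11,11‑trimethyltrideca‑2,6,12‑trienoate, via alkylzinc iodide 15 (not isolated)
Conditions: Zn dust, LiCl, THF, 25–40 °C; then 6, PdCl2(dppf) (5 mol %), THF, 40 °C
Reagents that add atoms: none
Why: Negishi coupling, in which zinc inserts into the primary C–I bond without touching ketone or enol ether and the alkylzinc couples with the vinyl triflate with retention, so that C12 ends cis to the ester (13E).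

Step 11
Reactants: 16 enol ether
Product: 17 methyl (2E)‑6‑acetyl‑3‑{[(tert‑butyldiphenylsilyl)oxy]methyl}‑7,11,11‑trimethyl‑13‑oxotrideca‑2,6‑dienoate
Conditions: 1 M aq. HCl, THF, 0 °C → rt
Reagents that add atoms: water, O
Why: Acid‑catalysed enol ether hydrolysis unmasks the C6 aldehyde while the tert‑butyldiphenylsilyl ether and the esters survive.

Step 12
Reactants: 17 acyclic keto aldehyde
Product: 20 methyl (13E)‑16‑[(tert‑butyldiphenylsilyl)oxy]‑8‑oxo‑17‑nor‑ent‑labda‑6,13‑dien‑15‑oate (trans‑fused enone; H‑5 and H‑9 on the face opposite CH3‑20), via keto aldehyde 18 (not isolated), via ketol 19 (not isolated)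
Conditions: (S)‑2‑[methoxy(diphenyl)methyl]pyrrolidine (20 mol %), ethyl 3,4‑dihydroxybenzoate (40 mol %), toluene, 40 °C; then p‑TsOH·H2O (30 mol %), 50 °C
Reagents that add atoms: none
Why: Proposed new method: the secondary amine condenses with the unhindered aldehyde to the (E)‑enamine, whose C5 adds 6‑exo‑trig to C10 of the catechol‑hydrogen‑bonded tetrasubstituted enone (ring A, quaternary C10), and in the acid stage the C8 acetyl group enolises towards C7 for a 6‑(enolexo)‑exo‑trig aldol addition to C6 and dehydration (ring B as the C6=C7–C8=O enone). The closest known reactions are the amine‑catalysed intramolecular Michael addition of aldehydes to enones and the diarylprolinol ether/catechol‑catalysed addition of aldehydes to vinyl ketones followed by acid‑mediated aldol condensation (Robinson‑type annulation); new are the tetrasubstituted acceptor and the quaternary centre. C5 is controlled by the catalyst, which shields one enamine face as in its intermolecular Michael additions, so the (S)‑amine should give the required C5 configuration. C10 follows from the chair‑like transition state with the enamine and the C9 arm equatorial and CH3‑20 axial (trans fusion), because the alternative puts the bulky C9 arm syn‑axial to a C4 methyl group. C9 is set by equilibration next to the C8 ketone (side chain equatorial), so both geometric isomers of the enone give the same product, since only the epimerisable C9 depends on alkene geometry. The step needs facial selectivity at C10 and the 6‑exo Michael mode over other closures; the three‑carbon tether with the C4 gem‑dimethyl group and the engagement of the aldehyde as enamine should secure both.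

Step 13
Reactants: 20 bicyclic enone
Product: 21 methyl (13E)‑16‑[(tert‑butyldiphenylsilyl)oxy]‑6,7‑epoxy‑8‑oxo‑17‑nor‑ent‑labd‑13‑en‑15‑oate (epoxide oxygen on the face opposite CH3‑20)
Conditions: t‑BuOOH (decane), DBU, CH2Cl2, 0 °C → rt
Reagents that add atoms: tert‑butyl hydroperoxide, CC(C)(C)OO
Why: Weitz–Scheffer nucleophilic epoxidation, in which the peroxide anion adds to C6 from the face opposite the two syn‑axial methyl groups (CH3‑20 and the axial C4 methyl); this sets the C6–O configuration and leaves the less electrophilic β,β‑disubstituted enoate alone.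

Step 14
Reactants: 21 epoxy ketone
Product: 23 methyl (13E)‑16‑[(tert‑butyldiphenylsilyl)oxy]‑6‑hydroxy‑17‑oxo‑ent‑labda‑7,13‑dien‑15‑oate (6‑OH on the face opposite CH3‑20), via epoxy enol ether 22 (not isolated)
Conditions: MeOCH2PPh3Cl, KN(SiMe3)2, THF, −78 → 0 °C; then 1 M aq. HCl, THF, 0 °C
Reagents that add atoms: (methoxymethyl)triphenylphosphonium chloride, [Cl-].COC[P+](c1ccccc1)(c1ccccc1)c1ccccc1; water, O
Why: Wittig methoxymethylenation of the C8 ketone, then acid‑induced vinylogous (SN2'‑type) opening of the allylic C7–O epoxide bond by the enol ether and collapse of the hemiacetal give the γ‑hydroxy enal, with the C6–O bond untouched (configuration retained) and C9 fixed with the equatorial side chain.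

Step 15
Reactants: 23 silyl‑protected hydroxy enal
Product: 24 methyl (13E)‑6,16‑dihydroxy‑17‑oxo‑ent‑labda‑7,13‑dien‑15‑oate
Conditions: Bu4NF, AcOH, THF, 0 °C → rt
Reagents that add atoms: none
Why: Fluoride‑mediated cleavage of the silyl ether, buffered with acetic acid to spare the base‑sensitive γ‑hydroxy enal.

Step 16
Reactants: 24 diol
Product: 25 CNP0134813.1
Conditions: acetic formic anhydride (1.1 equiv), pyridine, CH2Cl2, −40 °C
Reagents that add atoms: acetic formic anhydride, CC(=O)OC=O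
Why: Acyl transfer from the mixed anhydride delivers the formyl group, and the primary allylic C16 hydroxyl should react much faster than the secondary C6 hydroxyl, which is crowded by the equatorial C4 methyl group.

**Compound list**

1 | 2,2‑dimethylpent‑4‑enal | C=CCC(C)(C)C=O | starting material
2 | 1‑methoxy‑3,3‑dimethylhexa‑1,5‑diene (E/Z mixture) | COC=CC(C)(C)CC=C | intermediate
3 | methyl glycolate | COC(=O)CO | starting material
4 | methyl 2‑[(tert‑butyldiphenylsilyl)oxy]acetate | COC(=O)CO[Si](c1ccccc1)(c1ccccc1)C(C)(C)C | intermediate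
5 | methyl 4‑[(tert‑butyldiphenylsilyl)oxy]‑3‑oxobutanoate | COC(=O)CC(=O)CO[Si](c1ccccc1)(c1ccccc1)C(C)(C)C | intermediate
6 | methyl (2Z)‑4‑[(tert‑butyldiphenylsilyl)oxy]‑3‑{[(trifluoromethyl)sulfonyl]oxy}but‑2‑enoate | COC(=O)/C=C(\OS(=O)(=O)C(F)(F)F)CO[Si](c1ccccc1)(c1ccccc1)C(C)(C)C | intermediate
7 | pentane‑2,4‑dione | CC(=O)CC(C)=O | starting material
8 | tert‑butyl(2‑iodoethoxy)dimethylsilane | CC(C)(C)[Si](C)(C)OCCI | starting material
9 | 3‑{2‑[(tert‑butyldimethylsilyl)oxy]ethyl}pentane‑2,4‑dione | CC(=O)C(CCO[Si](C)(C)C(C)(C)C)C(C)=O | intermediate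
10 | 3‑{2‑[(tert‑butyldimethylsilyl)oxy]ethyl}‑4‑oxopent‑2‑en‑2‑yl trifluoromethanesulfonate (alkene geometry not defined) | CC(=O)C(CCO[Si](C)(C)C(C)(C)C)=C(C)OS(=O)(=O)C(F)(F)F | intermediate
11 | 9‑(6‑methoxy‑4,4‑dimethylhex‑5‑en‑1‑yl)‑9‑borabicyclo[3.3.1]nonane | COC=CC(C)(C)CCCB1C2CCCC1CCC2 | intermediate
12 | 3‑{2‑[(tert‑butyldimethylsilyl)oxy]ethyl}‑10‑methoxy‑4,8,8‑trimethyldeca‑3,9‑dien‑2‑one (double‑bond isomers) | CC(=O)C(CCO[Si](C)(C)C(C)(C)C)=C(C)CCCC(C)(C)C=COC | intermediate
13 | 3‑(2‑hydroxyethyl)‑10‑methoxy‑4,8,8‑trimethyldeca‑3,9‑dien‑2‑one | CC(=O)C(CCO)=C(C)CCCC(C)(C)C=COC | intermediate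
14 | 3‑(2‑iodoethyl)‑10‑methoxy‑4,8,8‑trimethyldeca‑3,9‑dien‑2‑one | CC(=O)C(CCI)=C(C)CCCC(C)(C)C=COC | intermediate
15 | (3‑acetyl‑10‑methoxy‑4,8,8‑trimethyldeca‑3,9‑dien‑1‑yl)zinc iodide | CC(=O)C(CC[Zn]I)=C(C)CCCC(C)(C)C=COC | intermediate
16 | methyl (2E)‑6‑acetyl‑3‑{[(tert‑butyldiphenylsilyl)oxy]methyl}‑13‑methoxy‑7,11,11‑trimethyltrideca‑2,6,12‑trienoate | COC(=O)/C=C(\CCC(C(C)=O)=C(C)CCCC(C)(C)C=COC)CO[Si](c1ccccc1)(c1ccccc1)C(C)(C)C | intermediate
17 | methyl (2E)‑6‑acetyl‑3‑{[(tert‑butyldiphenylsilyl)oxy]methyl}‑7,11,11‑trimethyl‑13‑oxotrideca‑2,6‑dienoate | COC(=O)/C=C(\CCC(C(C)=O)=C(C)CCCC(C)(C)CC=O)CO[Si](c1ccccc1)(c1ccccc1)C(C)(C)C | intermediate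
18 | methyl (2E)‑3‑{[(tert‑butyldiphenylsilyl)oxy]methyl}‑6‑(2‑formyl‑1,3,3‑trimethylcyclohexyl)‑7‑oxooct‑2‑enoate (formyl trans to the chain on the ring; C9 epimers) | COC(=O)/C=C(\CCC(C(C)=O)[C@]1(C)CCCC(C)(C)[C@H]1C=O)CO[Si](c1ccccc1)(c1ccccc1)C(C)(C)C | intermediate
19 | methyl (13E)‑16‑[(tert‑butyldiphenylsilyl)oxy]‑6‑hydroxy‑8‑oxo‑17‑nor‑ent‑labd‑13‑en‑15‑oate (trans‑fused; C6 and C9 epimers) | COC(=O)/C=C(\CCC1C(=O)CC(O)[C@@H]2C(C)(C)CCC[C@@]12C)CO[Si](c1ccccc1)(c1ccccc1)C(C)(C)C | intermediate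
20 | methyl (13E)‑16‑[(tert‑butyldiphenylsilyl)oxy]‑8‑oxo‑17‑nor‑ent‑labda‑6,13‑dien‑15‑oate (trans‑fused; H‑5 and H‑9 anti to CH3‑20) | COC(=O)/C=C(\CC[C@@H]1C(=O)C=C[C@@H]2C(C)(C)CCC[C@@]12C)CO[Si](c1ccccc1)(c1ccccc1)C(C)(C)C | intermediate
21 | methyl (13E)‑16‑[(tert‑butyldiphenylsilyl)oxy]‑6,7‑epoxy‑8‑oxo‑17‑nor‑ent‑labd‑13‑en‑15‑oate (epoxide oxygen anti to CH3‑20) | COC(=O)/C=C(\CC[C@@H]1C(=O)[C@H]3O[C@H]3[C@@H]2C(C)(C)CCC[C@@]12C)CO[Si](c1ccccc1)(c1ccccc1)C(C)(C)C | intermediate
22 | methyl (13E)‑16‑[(tert‑butyldiphenylsilyl)oxy]‑6,7‑epoxy‑17‑methoxy‑ent‑labda‑8(17),13‑dien‑15‑oate (enol ether geometry not defined) | COC(=O)/C=C(\CC[C@@H]1C(=COC)[C@H]3O[C@H]3[C@@H]2C(C)(C)CCC[C@@]12C)CO[Si](c1ccccc1)(c1ccccc1)C(C)(C)C | intermediate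
23 | methyl (13E)‑16‑[(tert‑butyldiphenylsilyl)oxy]‑6‑hydroxy‑17‑oxo‑ent‑labda‑7,13‑dien‑15‑oate (6‑OH anti to CH3‑20) | COC(=O)/C=C(\CC[C@@H]1C(C=O)=C[C@@H](O)[C@@H]2C(C)(C)CCC[C@@]12C)CO[Si](c1ccccc1)(c1ccccc1)C(C)(C)C | intermediate
24 | methyl (13E)‑6,16‑dihydroxy‑17‑oxo‑ent‑labda‑7,13‑dien‑15‑oate | COC(=O)/C=C(\CC[C@@H]1C(C=O)=C[C@@H](O)[C@@H]2C(C)(C)CCC[C@@]12C)CO | intermediate
25 | CNP0134813.1, methyl (2E)‑5‑[(1S,4R,4aR,8aS)‑2‑formyl‑4‑hydroxy‑5,5,8a‑trimethyl‑1,4,4a,5,6,7,8,8a‑octahydronaphthalen‑1‑yl]‑3‑[(formyloxy)methyl]pent‑2‑enoate | COC(=O)/C=C(\CC[C@@H]1C(C=O)=C[C@@H](O)[C@@H]2C(C)(C)CCC[C@@]12C)COC=O | target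

**Step count and risks**

Total step count: 16. Longest linear sequence: 12 steps (steps 5–16, from pentane‑2,4‑dione).

Steps most likely to fail:

1. Step 12 (proposed new method). The hindered enamine may not add to the tetrasubstituted, only hydrogen‑bond‑activated acceptor, so that no ring A forms. Facial control at C10 may be insufficient, and a vinylogous aldol closure from C1 to C6 may compete. Should the sense of induction be opposite, the (R)‑amine is used. Fallback with known chemistry, from 17 back to 20: TBSOTf, Et3N, CH2Cl2, −78 °C silylates the aldehyde selectively to the tert‑butyldimethylsilyl enol ether F1. TiCl4, CH2Cl2, −78 °C then effects the intramolecular Mukaiyama–Michael addition, the established way to add to hindered β,β‑disubstituted enones, and gives after aqueous work‑up the keto aldehyde as a racemate, that is 18 together with ent‑18 F2. p‑TsOH·H2O, toluene, 50 °C closes ring B through the ketol (19 together with ent‑19 F3) to the racemic enone (20 together with ent‑20 F4). Preparative chromatography on a cellulose tris(3,5‑dimethylphenylcarbamate) phase separates 20 from ent‑20 F4, and the route continues at 20.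

2. Step 14. Olefination of the hindered C8 ketone may be sluggish, and the basic ylide may scramble the geometry of the side‑chain enoate by γ‑deprotonation. Fallback from 21 back to 23: Zn, CH2Br2, TiCl4, THF/CH2Cl2, 0 °C (non‑basic Takai–Lombardo methylenation, suited to hindered enolisable ketones) gives vinyl epoxide F5. Pd(PPh3)4 (cat.), AcOH, THF opens it in 1,4‑fashion through the π‑allylpalladium alkoxide, with acetate at the exocyclic terminus C17 and the C6–O bond untouched, to hydroxy acetate F6. K2CO3, MeOH, 0 °C gives allylic diol F7. TEMPO (cat.), PhI(OAc)2, CH2Cl2 oxidises only the primary allylic alcohol and returns 23.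

3. Step 16. Chemoselectivity may be lost through formylation of the C6 hydroxyl or acetyl transfer, and the γ‑hydroxy enal may degrade during acylation. Fallback from 22 to 25, with the C6 hydroxyl unveiled last: the acid treatment of step 14 is left out and 22 is isolated on triethylamine‑deactivated silica. Bu4NF, THF, 0 °C gives primary alcohol F8. Acetic formic anhydride, pyridine, CH2Cl2, −40 °C gives formate F9, with no other hydroxyl present. Aqueous oxalic acid, THF, 0 °C then opens the epoxy enol ether as in step 14 and gives 25 directly.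

Further compounds
F1 | step 12 | tert‑butyldimethylsilyl enol ether of 17 | COC(=O)/C=C(\CCC(C(C)=O)=C(C)CCCC(C)(C)C=CO[Si](C)(C)C(C)(C)C)CO[Si](c1ccccc1)(c1ccccc1)C(C)(C)C
F2 | step 12 | ent‑18 (enantiomer of keto aldehyde 18) | COC(=O)/C=C(\CCC(C(C)=O)[C@@]1(C)CCCC(C)(C)[C@@H]1C=O)CO[Si](c1ccccc1)(c1ccccc1)C(C)(C)C
F3 | step 12 | ent‑19 (enantiomer of ketol 19) | COC(=O)/C=C(\CCC1C(=O)CC(O)[C@H]2C(C)(C)CCC[C@]12C)CO[Si](c1ccccc1)(c1ccccc1)C(C)(C)C
F4 | step 12 | ent‑20 (enantiomer of enone 20) | COC(=O)/C=C(\CC[C@H]1C(=O)C=C[C@H]2C(C)(C)CCC[C@]12C)CO[Si](c1ccccc1)(c1ccccc1)C(C)(C)C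
F5 | step 14 | vinyl epoxide, methyl (13E)‑16‑[(tert‑butyldiphenylsilyl)oxy]‑6,7‑epoxy‑ent‑labda‑8(17),13‑dien‑15‑oate | COC(=O)/C=C(\CC[C@@H]1C(=C)[C@H]3O[C@H]3[C@@H]2C(C)(C)CCC[C@@]12C)CO[Si](c1ccccc1)(c1ccccc1)C(C)(C)C
F6 | step 14 | hydroxy acetate, methyl (13E)‑17‑acetoxy‑16‑[(tert‑butyldiphenylsilyl)oxy]‑6‑hydroxy‑ent‑labda‑7,13‑dien‑15‑oate | COC(=O)/C=C(\CC[C@@H]1C(COC(C)=O)=C[C@@H](O)[C@@H]2C(C)(C)CCC[C@@]12C)CO[Si](c1ccccc1)(c1ccccc1)C(C)(C)C
F7 | step 14 | diol, methyl (13E)‑16‑[(tert‑butyldiphenylsilyl)oxy]‑6,17‑dihydroxy‑ent‑labda‑7,13‑dien‑15‑oate | COC(=O)/C=C(\CC[C@@H]1C(CO)=C[C@@H](O)[C@@H]2C(C)(C)CCC[C@@]12C)CO[Si](c1ccccc1)(c1ccccc1)C(C)(C)C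
F8 | step 16 | primary alcohol, methyl (13E)‑6,7‑epoxy‑16‑hydroxy‑17‑methoxy‑ent‑labda‑8(17),13‑dien‑15‑oate | COC(=O)/C=C(\CC[C@@H]1C(=COC)[C@H]3O[C@H]3[C@@H]2C(C)(C)CCC[C@@]12C)CO
F9 | step 16 | formate, methyl (13E)‑6,7‑epoxy‑16‑formyloxy‑17‑methoxy‑ent‑labda‑8(17),13‑dien‑15‑oate | COC(=O)/C=C(\CC[C@@H]1C(=COC)[C@H]3O[C@H]3[C@@H]2C(C)(C)CCC[C@@]12C)COC=O
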